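**Retrosynthetic overview**

1. Target 36 ⇒ two amide N–CO bonds (trichloroacetylpyrroles 33 and 35) and two imidazole C2–N bonds (lithiation, azide transfer) ⇒ all-trans, C2-symmetric cyclobutane diester 21.
2. 21 ⇒ Wolff ring contraction of the 3-diazo-2-oxocyclopentane-1-carboxylate 18, which makes the cyclobutane bond between the two ring carbons that carry the CH2N arms.
3. 18 ⇒ diazo transfer and Dieckmann closure of the (3S,4S)-adipate 13 ⇒ SmI2 β,β-hydrodimerisation of the urocanoyl imide 10 (bond between the two imidazolyl-bearing ring carbons, both stereocentres) ⇒ urocanic acid 1.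
4. Feature used: each half of the cyclobutane, imidazole C4–ring CH–ring CH–CH2N, is the carbon chain of urocanic acid at lower oxidation level, so the four-membered ring is a head-to-head urocanate dimer joined through its two β-carbons and its two α-carbons.
5. Ring order: cyclopentanone (step 7), then cyclobutane by contraction (step 10); the imidazole and pyrrole rings are bought.

Key step: step 10

Assumption: in step 5 the chelated s-cis enoyl imide is taken to couple at the β-carbon face anti to the benzyl group, which makes the (R)-auxiliary the one that delivers the (3S,4S)-adipate; if the sense is the reverse, the (S)-antipode is used and nothing else changes.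

Descriptors of the cyclobutanes use the numbering C1/C2 = carbons bearing the one-carbon arms, C3/C4 = carbons bearing the imidazoles. The switch from (1S,2S,3R,4R) in the oxygen series to (1R,2R,3S,4S) in the nitrogen series is a priority effect only; no centre is inverted.

**Route**

Step 1
Reactants: 1 urocanic acid; 2 methanol
Product: 3 methyl urocanate
Conditions: H2SO4 (2 equiv), MeOH, reflux; aq. NaHCO3
Reagents that add atoms: methanol, CO
Why: Fischer esterification masks the carboxylic acid so that the sulfamoyl chloride of step 2 meets only the ring NH, and it leaves the E-alkene untouched.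

Step 2
Reactants: 3 methyl urocanate; 4 dimethylsulfamoyl chloride
Product: 5 methyl (E)-3-[1-(dimethylsulfamoyl)imidazol-4-yl]prop-2-enoate
Conditions: Me2NSO2Cl (1.1 equiv), Et3N (1.5 equiv), MeCN, 23 °C
Reagents that add atoms: dimethylsulfamoyl chloride, CN(C)S(=O)(=O)Cl
Why: N-sulfonylation of the imidazole, in which the 1,4-isomer (sulfamoyl on the nitrogen remote from the side chain) is favoured sterically and by amine-mediated sulfamoyl equilibration.

Step 3
Reactants: 5 methyl (E)-3-[1-(dimethylsulfamoyl)imidazol-4-yl]prop-2-enoate; 6 lithium hydroxide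
Product: 7 (E)-3-[1-(dimethylsulfamoyl)imidazol-4-yl]prop-2-enoic acid
Conditions: LiOH·H2O (1.5 equiv), THF/H2O, 0 °C; HCl to pH 3
Reagents that add atoms: lithium hydroxide, [Li+].[OH-]
Why: Saponification of an unhindered methyl ester at 0 °C, conditions under which the sulfamoyl imidazole (cleaved only by hot aqueous acid or alkali) should persist.

Step 4
Reactants: 7 (E)-3-[1-(dimethylsulfamoyl)imidazol-4-yl]prop-2-enoic acid; 8 (R)-4-benzyloxazolidin-2-one
Product: 10 (R)-4-benzyl-3-[(E)-3-[1-(dimethylsulfamoyl)imidazol-4-yl]prop-2-enoyl]oxazolidin-2-one, via mixed pivalic anhydride 9 (not isolated)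
Conditions: t-BuCOCl (1.05 equiv), Et3N (2.5 equiv), THF, −20 °C; then LiCl, 8, −20 → 23 °C
Reagents that add atoms: (R)-4-benzyloxazolidin-2-one, O=C1N[C@H](Cc2ccccc2)CO1
Why: N-acylation of the oxazolidinone by the mixed-anhydride method, the lithium-complexed oxazolidinone attacking the less hindered acryloyl carbonyl of 9.

Step 5
Reactants: 10 (R)-4-benzyl-3-[(E)-3-[1-(dimethylsulfamoyl)imidazol-4-yl]prop-2-enoyl]oxazolidin-2-one (two molecules)
Product: 11 (3S,4S)-1,6-bis[(R)-4-benzyl-2-oxooxazolidin-3-yl]-3,4-bis[1-(dimethylsulfamoyl)imidazol-4-yl]hexane-1,6-dione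
Conditions: SmI2 (2.2 equiv), t-BuOH (2.5 equiv), THF, −78 → −20 °C
Reagents that add atoms: none
Why: Reductive β,β-hydrodimerisation of a conjugated acyl derivative with SmI2: electron transfer gives a trivalent samarium chelate of the s-cis radical enolate (both imide carbonyls bound), two of which join at their β-carbons on the face anti to the benzyl group, so that like faces couple and both new stereocentres are set as the C2-symmetric (3S,4S) pair before the bis-enolate is protonated by t-BuOH.

Step 6
Reactants: 11 the bis-imide of step 5; 12 sodium methoxide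
Product: 13 dimethyl (3S,4S)-3,4-bis[1-(dimethylsulfamoyl)imidazol-4-yl]hexanedioate
Conditions: NaOMe (2.2 equiv), MeOH/CH2Cl2, 0 °C; aq. NH4Cl
Reagents that add atoms: sodium methoxide, [Na+].[O-]C
Why: Transesterification of an N-acyl oxazolidinone, in which methoxide attacks the exocyclic carbonyl of the α-unbranched imide and releases the auxiliary, while the stereocentres, β to the carbonyls, cannot epimerise.

Step 7
Reactants: 13 dimethyl (3S,4S)-3,4-bis[1-(dimethylsulfamoyl)imidazol-4-yl]hexanedioate
Product: 14 methyl (1S,4S,5R)-2-oxo-4,5-bis[1-(dimethylsulfamoyl)imidazol-4-yl]cyclopentane-1-carboxylate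
Conditions: LiN(SiMe3)2 (2.2 equiv), THF, −78 → 0 °C; AcOH
Reagents that add atoms: none
Why: Dieckmann condensation (5-exo-trig acyl substitution of one ester by the enolate of the other, driven by deprotonation of the β-keto ester); the C2 symmetry of 13 makes the two possible closures identical, and C1 should settle on quench as the epimer trans to the C5 imidazolyl, though it stays labile.

Step 8
Reactants: 14 the β-keto ester of step 7; 15 tert-butoxybis(dimethylamino)methane (Bredereck's reagent)
Product: 16 methyl (1S,4R,5R)-3-[(E)-(dimethylamino)methylidene]-2-oxo-4,5-bis[1-(dimethylsulfamoyl)imidazol-4-yl]cyclopentane-1-carboxylate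
Conditions: t-BuOCH(NMe2)2 (1.5 equiv), toluene, 70 °C
Reagents that add atoms: tert-butoxybis(dimethylamino)methane, CN(C)C(OC(C)(C)C)N(C)C
Why: Aminomethylenation of a ketone α-methylene with an aminal ester: only C3 carries the two hydrogens needed for loss of dimethylamine to the vinylogous amide, so any adduct at the acidic C1–H reverts and the carbon that must become the carbene centre is activated regiospecifically.

Step 9
Reactants: 16 the enaminone of step 8; 17 4-methylbenzenesulfonyl azide (tosyl azide)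
Product: 18 methyl (1S,4S,5R)-3-diazo-2-oxo-4,5-bis[1-(dimethylsulfamoyl)imidazol-4-yl]cyclopentane-1-carboxylate
Conditions: 4-MeC6H4SO2N3 (1.2 equiv), MeCN, 0 → 23 °C
Reagents that add atoms: tosyl azide, Cc1ccc(cc1)S(=O)(=O)N=[N+]=[N-]
Why: Diazo transfer to an enaminone (dipolar cycloaddition of the sulfonyl azide to the electron-rich C=C, then cycloreversion with loss of the N-sulfonylformamidine), chosen because it needs no base and so leaves alone the C1–H of the β-keto ester, which under basic transfer conditions would be azidated with ring cleavage.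

Step 10
Reactants: 18 the diazoketone of step 9; 2 methanol
Product: 21 dimethyl (1S,2S,3R,4R)-3,4-bis[1-(dimethylsulfamoyl)imidazol-4-yl]cyclobutane-1,2-dicarboxylate (all-trans), via ketene 19 (not isolated), via kinetic diester epimer mixture 20 (not isolated)
Conditions: hν (medium-pressure Hg lamp, Pyrex, λ > 300 nm), degassed MeOH, 0 °C; then NaOMe (0.5 equiv), 23 → 40 °C; AcOH
Reagents that add atoms: methanol, CO
Why: Photoexcitation of 18 expels N2 while ring carbon C1 (the ester-bearing carbon) shifts from the carbonyl carbon C2 to the diazo carbon C3, the photochemical Wolff rearrangement of a cyclic 2-diazoketone used as a ring contraction, and methanol adds to the exocyclic ketene 19 to give diester 20. The cyclobutane is closed by this 1,2-shift inside the five-membered ring (the C1–C3 bond forms as the C1–C2 bond breaks), not by cyclisation of an open chain, and the extruded C2 becomes the ester carbon, later the CH2N carbon, on C3. The migrating carbon moves suprafacially with retention, so its ester stays trans to the neighbouring imidazolyl carbon. The stereocentre created at the former diazo carbon arises by protonation of the ester enol, probably from the face away from both neighbours, and is therefore corrected in the same flask by NaOMe, which equilibrates both ester-bearing carbons to the all-trans array, the thermodynamic minimum once the two non-epimerisable imidazolyl carbons are fixed trans by step 5. The step needs ring contraction to win over 1,2-hydride shift from C4 and over O–H insertion into methanol; the ring holds the diazoketone s-cis, the geometry from which the singlet excited state rearranges in concert with nitrogen loss, and C1 is the only group on the carbonyl carbon that can migrate.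

Step 11
Reactants: 21 the all-trans diester of step 10
Product: 22 [(1S,2S,3R,4R)-3,4-bis[1-(dimethylsulfamoyl)imidazol-4-yl]cyclobutane-1,2-diyl]dimethanol
Conditions: LiBH4 (4 equiv), THF/MeOH, 0 → 23 °C
Reagents that add atoms: none
Why: Methanol-accelerated LiBH4 reduction of the two methyl esters, which should spare the sulfamoyl imidazoles and touches no stereocentre.

Step 12
Reactants: 22 the diol of step 11; 23 tert-butyldimethylsilyl chloride
Product: 24 the bis(tert-butyldimethylsilyl) ether of 22, (1S,2S,3R,4R)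
Conditions: t-BuMe2SiCl (2.5 equiv), imidazole, DMF, 23 °C
Reagents that add atoms: tert-butyldimethylsilyl chloride, CC(C)(C)[Si](C)(C)Cl
Why: Silyl ether formation removes the two acidic OH groups before the organolithium step and withstands n-BuLi at −78 °C.

Step 13
Reactants: 24 the bis-silyl ether of step 12; 17 tosyl azide
Product: 26 the bis(2-azidoimidazole) bis-silyl ether, (1S,2S,3R,4R), via dilithio species 25 (not isolated)
Conditions: n-BuLi (2.2 equiv), THF, −78 °C; then 4-MeC6H4SO2N3 (2.5 equiv), −78 → 0 °C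
Reagents that add atoms: tosyl azide, Cc1ccc(cc1)S(=O)(=O)N=[N+]=[N-]
Why: Directed lithiation, the sulfamoyl imidazole being deprotonated at C2 (between the two nitrogens), followed by electrophilic azide transfer in which the triazenyl adduct collapses to the 2-azide and sulfinate.

Step 14
Reactants: 26 the bis(2-azidoimidazole) bis-silyl ether of step 13
Product: 27 [(1S,2S,3R,4R)-3,4-bis[2-azido-1-(dimethylsulfamoyl)imidazol-4-yl]cyclobutane-1,2-diyl]dimethanol
Conditions: HF·pyridine, THF, 0 → 23 °C
Reagents that add atoms: none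
Why: Fluoride cleavage of the silyl ethers under mildly acidic conditions that the azides and sulfamoyl groups tolerate.

Step 15
Reactants: 27 the bis-azido diol of step 14; 28 sodium azide
Product: 30 (1R,2R,3S,4S)-1,2-bis(azidomethyl)-3,4-bis[2-azido-1-(dimethylsulfamoyl)imidazol-4-yl]cyclobutane, via bis-mesylate 29 (not isolated)
Conditions: MeSO2Cl (2.5 equiv), Et3N, CH2Cl2, 0 °C; then NaN3 (6 equiv), DMF, 60 °C
Reagents that add atoms: sodium azide, [Na+].[N-]=[N+]=[N-]
Why: Mesylation and SN2 displacement by azide at the two primary cyclobutylmethyl carbons, which leaves the ring stereocentres untouched; the azide-rich product is handled on small scale, in solution and below 40 °C.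

Step 16
Reactants: 30 the tetraazide of step 15
Product: 31 (1R,2R,3S,4S)-1,2-bis(aminomethyl)-3,4-bis[2-amino-1-(dimethylsulfamoyl)imidazol-4-yl]cyclobutane
Conditions: H2 (1 atm), 10% Pd/C, MeOH, 23 °C
Reagents that add atoms: none
Why: Catalytic hydrogenation reduces the two alkyl and the two heteroaryl azides to amines in one operation with loss of N2.

Step 17
Reactants: 31 the sulfamoyl-protected tetraamine of step 16
Product: 32 (1R,2R,3S,4S)-1,2-bis(aminomethyl)-3,4-bis(2-amino-1H-imidazol-5-yl)cyclobutane (free base)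
Conditions: HCl (4 M aq.)/MeOH, reflux; then hydroxide-form anion-exchange resin
Reagents that add atoms: none
Why: Acid hydrolysis of the N–S bond of the sulfamoyl imidazoles, the standard removal of this group, with all amino groups protected as their salts until the resin releases the free base.

Step 18
Reactants: 32 the diamine of step 17; 33 4-bromo-2-(trichloroacetyl)pyrrole
Product: 34 N-[[(1R,2R,3S,4S)-2-(aminomethyl)-3,4-bis(2-amino-1H-imidazol-5-yl)cyclobutyl]methyl]-4-bromo-1H-pyrrole-2-carboxamide
Conditions: HCl (1.0 equiv, in MeOH), DMF, 0 °C; then 33 (1.0 equiv), 0 → 23 °C; aq. NaHCO3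
Reagents that add atoms: 4-bromo-2-(trichloroacetyl)pyrrole, O=C(c1cc(Br)c[nH]1)C(Cl)(Cl)Cl
Why: Haloform-type acyl transfer from a trichloromethyl ketone to a primary amine; one equivalent of acid parks a proton on one of the two aliphatic amines (the most basic sites), so acylation should stop at the mono-amide, either arm gives the same compound because the two are related by the C2 axis, and the 2-aminoimidazoles are too weakly nucleophilic to compete.

Step 19
Reactants: 34 the mono-amide of step 18; 35 2-(trichloroacetyl)pyrrole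
Product: 36 desbromosceptrine
Conditions: 35 (1.2 equiv), DMF, 23 °C
Reagents that add atoms: 2-(trichloroacetyl)pyrrole, O=C(c1ccc[nH]1)C(Cl)(Cl)Cl
Why: The same acyl transfer to the remaining free primary amine installs the second, bromine-free pyrrole amide and completes the target.

**Compound list**

1 | urocanic acid | OC(=O)/C=C/c1c[nH]cn1 | starting material
2 | methanol | CO | starting material
3 | methyl urocanate | COC(=O)/C=C/c1c[nH]cn1 | intermediate
4 | dimethylsulfamoyl chloride | CN(C)S(=O)(=O)Cl | starting material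
5 | methyl (E)-3-[1-(dimethylsulfamoyl)imidazol-4-yl]prop-2-enoate | COC(=O)/C=C/c1cn(S(=O)(=O)N(C)C)cn1 | intermediate
6 | lithium hydroxide | [Li+].[OH-] | starting material
7 | (E)-3-[1-(dimethylsulfamoyl)imidazol-4-yl]prop-2-enoic acid | OC(=O)/C=C/c1cn(S(=O)(=O)N(C)C)cn1 | intermediate
8 | (R)-4-benzyloxazolidin-2-one | O=C1N[C@H](Cc2ccccc2)CO1 | starting material
9 | mixed anhydride of 7 and pivalic acid | CC(C)(C)C(=O)OC(=O)/C=C/c1cn(S(=O)(=O)N(C)C)cn1 | intermediate
10 | (R)-4-benzyl-3-[(E)-3-[1-(dimethylsulfamoyl)imidazol-4-yl]prop-2-enoyl]oxazolidin-2-one | O=C(/C=C/c1cn(S(=O)(=O)N(C)C)cn1)N1[C@H](Cc2ccccc2)COC1=O | intermediate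
11 | (3S,4S)-1,6-bis[(R)-4-benzyl-2-oxooxazolidin-3-yl]-3,4-bis[1-(dimethylsulfamoyl)imidazol-4-yl]hexane-1,6-dione | O=C(C[C@H](c1cn(S(=O)(=O)N(C)C)cn1)[C@@H](c1cn(S(=O)(=O)N(C)C)cn1)CC(=O)N1[C@H](Cc2ccccc2)COC1=O)N1[C@H](Cc2ccccc2)COC1=O | intermediate
12 | sodium methoxide | [Na+].[O-]C | starting material
13 | dimethyl (3S,4S)-3,4-bis[1-(dimethylsulfamoyl)imidazol-4-yl]hexanedioate | COC(=O)C[C@H](c1cn(S(=O)(=O)N(C)C)cn1)[C@@H](c1cn(S(=O)(=O)N(C)C)cn1)CC(=O)OC | intermediate
14 | methyl (1S,4S,5R)-2-oxo-4,5-bis[1-(dimethylsulfamoyl)imidazol-4-yl]cyclopentane-1-carboxylate (ester trans to the C5 imidazolyl, the two imidazolyls trans) | CN(C)S(=O)(=O)n1cnc(c1)[C@H]2CC(=O)[C@@H](C(=O)OC)[C@@H]2c1cn(S(=O)(=O)N(C)C)cn1 | intermediate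
15 | tert-butoxybis(dimethylamino)methane | CN(C)C(OC(C)(C)C)N(C)C | starting material
16 | methyl (1S,4R,5R)-3-[(E)-(dimethylamino)methylidene]-2-oxo-4,5-bis[1-(dimethylsulfamoyl)imidazol-4-yl]cyclopentane-1-carboxylate | CN(C)/C=C1/C(=O)[C@@H](C(=O)OC)[C@H](c2cn(S(=O)(=O)N(C)C)cn2)[C@H]1c1cn(S(=O)(=O)N(C)C)cn1 | intermediate
17 | 4-methylbenzenesulfonyl azide | Cc1ccc(cc1)S(=O)(=O)N=[N+]=[N-] | starting material
18 | methyl (1S,4S,5R)-3-diazo-2-oxo-4,5-bis[1-(dimethylsulfamoyl)imidazol-4-yl]cyclopentane-1-carboxylate | CN(C)S(=O)(=O)n1cnc(c1)[C@H]2C(=[N+]=[N-])C(=O)[C@@H](C(=O)OC)[C@@H]2c1cn(S(=O)(=O)N(C)C)cn1 | intermediate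
19 | methyl (1S,3R,4R)-3,4-bis[1-(dimethylsulfamoyl)imidazol-4-yl]-2-(oxomethylidene)cyclobutane-1-carboxylate (ketene) | CN(C)S(=O)(=O)n1cnc(c1)[C@H]2C(=C=O)[C@@H](C(=O)OC)[C@@H]2c1cn(S(=O)(=O)N(C)C)cn1 | intermediate
20 | dimethyl (2S,3R,4R)-3,4-bis[1-(dimethylsulfamoyl)imidazol-4-yl]cyclobutane-1,2-dicarboxylate, mixture of C1 epimers | CN(C)S(=O)(=O)n1cnc(c1)[C@H]2C(C(=O)OC)[C@@H](C(=O)OC)[C@@H]2c1cn(S(=O)(=O)N(C)C)cn1 | intermediate
21 | dimethyl (1S,2S,3R,4R)-3,4-bis[1-(dimethylsulfamoyl)imidazol-4-yl]cyclobutane-1,2-dicarboxylate (all-trans) | CN(C)S(=O)(=O)n1cnc(c1)[C@H]2[C@H](C(=O)OC)[C@@H](C(=O)OC)[C@@H]2c1cn(S(=O)(=O)N(C)C)cn1 | intermediate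
22 | [(1S,2S,3R,4R)-3,4-bis[1-(dimethylsulfamoyl)imidazol-4-yl]cyclobutane-1,2-diyl]dimethanol (all-trans) | CN(C)S(=O)(=O)n1cnc(c1)[C@H]2[C@H](CO)[C@@H](CO)[C@@H]2c1cn(S(=O)(=O)N(C)C)cn1 | intermediate
23 | tert-butyldimethylsilyl chloride | CC(C)(C)[Si](C)(C)Cl | starting material
24 | (1S,2S,3R,4R)-1,2-bis[(tert-butyldimethylsilyloxy)methyl]-3,4-bis[1-(dimethylsulfamoyl)imidazol-4-yl]cyclobutane | CN(C)S(=O)(=O)n1cnc(c1)[C@H]2[C@H](CO[Si](C)(C)C(C)(C)C)[C@@H](CO[Si](C)(C)C(C)(C)C)[C@@H]2c1cn(S(=O)(=O)N(C)C)cn1 | intermediate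
25 | 2,2'-dilithio derivative of 24 (lithium at C2 of each imidazole) | CN(C)S(=O)(=O)n1c([Li])nc(c1)[C@H]2[C@H](CO[Si](C)(C)C(C)(C)C)[C@@H](CO[Si](C)(C)C(C)(C)C)[C@@H]2c1cn(S(=O)(=O)N(C)C)c([Li])n1 | intermediate
26 | (1S,2S,3R,4R)-1,2-bis[(tert-butyldimethylsilyloxy)methyl]-3,4-bis[2-azido-1-(dimethylsulfamoyl)imidazol-4-yl]cyclobutane | CN(C)S(=O)(=O)n1c(N=[N+]=[N-])nc(c1)[C@H]2[C@H](CO[Si](C)(C)C(C)(C)C)[C@@H](CO[Si](C)(C)C(C)(C)C)[C@@H]2c1cn(S(=O)(=O)N(C)C)c(N=[N+]=[N-])n1 | intermediate
27 | [(1S,2S,3R,4R)-3,4-bis[2-azido-1-(dimethylsulfamoyl)imidazol-4-yl]cyclobutane-1,2-diyl]dimethanol | CN(C)S(=O)(=O)n1c(N=[N+]=[N-])nc(c1)[C@H]2[C@H](CO)[C@@H](CO)[C@@H]2c1cn(S(=O)(=O)N(C)C)c(N=[N+]=[N-])n1 | intermediate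
28 | sodium azide | [Na+].[N-]=[N+]=[N-] | starting material
29 | bis(methanesulfonate) of 27, (1S,2S,3R,4R) | CN(C)S(=O)(=O)n1c(N=[N+]=[N-])nc(c1)[C@H]2[C@H](COS(C)(=O)=O)[C@@H](COS(C)(=O)=O)[C@@H]2c1cn(S(=O)(=O)N(C)C)c(N=[N+]=[N-])n1 | intermediate
30 | (1R,2R,3S,4S)-1,2-bis(azidomethyl)-3,4-bis[2-azido-1-(dimethylsulfamoyl)imidazol-4-yl]cyclobutane | CN(C)S(=O)(=O)n1c(N=[N+]=[N-])nc(c1)[C@H]2[C@H](CN=[N+]=[N-])[C@@H](CN=[N+]=[N-])[C@@H]2c1cn(S(=O)(=O)N(C)C)c(N=[N+]=[N-])n1 | intermediate
31 | (1R,2R,3S,4S)-1,2-bis(aminomethyl)-3,4-bis[2-amino-1-(dimethylsulfamoyl)imidazol-4-yl]cyclobutane | CN(C)S(=O)(=O)n1c(N)nc(c1)[C@H]2[C@H](CN)[C@@H](CN)[C@@H]2c1cn(S(=O)(=O)N(C)C)c(N)n1 | intermediate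
32 | (1R,2R,3S,4S)-1,2-bis(aminomethyl)-3,4-bis(2-amino-1H-imidazol-5-yl)cyclobutane | Nc1ncc([C@H]2[C@H](CN)[C@@H](CN)[C@@H]2c2cnc(N)[nH]2)[nH]1 | intermediate
33 | 4-bromo-2-(trichloroacetyl)pyrrole | O=C(c1cc(Br)c[nH]1)C(Cl)(Cl)Cl | starting material
34 | N-[[(1R,2R,3S,4S)-2-(aminomethyl)-3,4-bis(2-amino-1H-imidazol-5-yl)cyclobutyl]methyl]-4-bromo-1H-pyrrole-2-carboxamide | Nc1ncc([C@H]2[C@H](CN)[C@@H](CNC(=O)c3cc(Br)c[nH]3)[C@@H]2c2cnc(N)[nH]2)[nH]1 | intermediate
35 | 2-(trichloroacetyl)pyrrole | O=C(c1ccc[nH]1)C(Cl)(Cl)Cl | starting material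
36 | desbromosceptrine, 4-bromo-N-[[(1R,2R,3S,4S)-3,4-bis(2-amino-1H-imidazol-5-yl)-2-[(1H-pyrrole-2-carbonylamino)methyl]cyclobutyl]methyl]-1H-pyrrole-2-carboxamide | Nc1ncc([C@H]2[C@H](CNC(=O)c3ccc[nH]3)[C@@H](CNC(=O)c3cc(Br)c[nH]3)[C@@H]2c2cnc(N)[nH]2)[nH]1 | target

**Step count and risks**

Total step count: 19. Longest linear sequence: 19 steps (1 → 36); the route is fully linear.

Steps most likely to fail:

Step 10 (Wolff ring contraction). After nitrogen loss the excited diazoketone may be diverted into 1,2-hydride shift from C4 or into O–H insertion of methanol, and the strain of the forming four-membered ring may slow the contraction relative to both. The fallback makes the same ring bond by oxidative enolate coupling instead of by a shift. It sets out from 13: double deprotonation with LiN(i-Pr)2 (2.2 equiv, THF, −78 °C) gives the dilithium bis-enolate F1, whose two α-carbons are joined intramolecularly by oxidation with CuBr2 (2.2 equiv, −78 → 0 °C) to the cyclobutane diester as a mixture of isomers at the two ester-bearing carbons F2. NaOMe in MeOH equilibrates this mixture to the all-trans diester, and the route is rejoined at 21.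

Step 5 (hydrodimerisation). The two β-carbons may couple with poor facial control by the auxiliary or with the opposite sense, the radical anion may be protonated before it couples, and the sulfamoyl N–S bonds may be reduced. The fallback gives up auxiliary control and resolves instead. It sets out from 5: hydrodimerisation of the simple ester (SmI2, THF/HMPA, t-BuOH, 0 °C), a coupling of acrylates known to favour the threo isomer, gives the racemic threo diester F3, which is resolved by preparative chromatography on a chiral stationary phase (amylose tris(3,5-dimethylphenylcarbamate)). The (3S,4S)-enantiomer is 13, where the route is rejoined; steps 3, 4 and 6 then fall away.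

Step 8 (aminomethylenation). The acidic C1–H of the β-keto ester may intercept the aminal ester (C1 adducts, O-alkylation of the enol), so that condensation at the C3 methylene stalls. The fallback is the classical deformylative diazo transfer through the dianion. It sets out from 14: NaH (1.0 equiv), then LiN(i-Pr)2 (1.1 equiv) in THF at −78 °C give the sodium lithium dianion F4, which reacts with ethyl formate at C3, the later-formed and more reactive carbanion, to give after AcOH quench the hydroxymethylidene ketone F5. MeSO2N3 and Et3N in MeCN then transfer the diazo group to C3 with loss of the formyl group, and the route is rejoined at 18 (step 9 falls away).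

Further compounds
F1 | step 10 | dilithium bis-enolate of dimethyl (3S,4S)-3,4-bis[1-(dimethylsulfamoyl)imidazol-4-yl]hexanedioate | COC([O-])=C[C@H](c1cn(S(=O)(=O)N(C)C)cn1)[C@@H](c1cn(S(=O)(=O)N(C)C)cn1)C=C([O-])OC.[Li+].[Li+]
F2 | step 10 | dimethyl (3R,4R)-3,4-bis[1-(dimethylsulfamoyl)imidazol-4-yl]cyclobutane-1,2-dicarboxylate, mixture of isomers at C1 and C2 | CN(C)S(=O)(=O)n1cnc(c1)[C@H]2C(C(=O)OC)C(C(=O)OC)[C@@H]2c1cn(S(=O)(=O)N(C)C)cn1
F3 | step 5 | racemic threo dimethyl 3,4-bis[1-(dimethylsulfamoyl)imidazol-4-yl]hexanedioate, (3S,4S) and (3R,4R) enantiomers | COC(=O)C[C@H](c1cn(S(=O)(=O)N(C)C)cn1)[C@@H](c1cn(S(=O)(=O)N(C)C)cn1)CC(=O)OC.COC(=O)C[C@@H](c1cn(S(=O)(=O)N(C)C)cn1)[C@H](c1cn(S(=O)(=O)N(C)C)cn1)CC(=O)OC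
F4 | step 8 | sodium lithium C1,C3-dianion of 14 | COC(=O)C1=C([O-])[CH-][C@H](c2cn(S(=O)(=O)N(C)C)cn2)[C@H]1c1cn(S(=O)(=O)N(C)C)cn1.[Na+].[Li+]
F5 | step 8 | methyl (1S,4R,5R)-3-[(Z)-hydroxymethylidene]-2-oxo-4,5-bis[1-(dimethylsulfamoyl)imidazol-4-yl]cyclopentane-1-carboxylate | O/C=C1\C(=O)[C@@H](C(=O)OC)[C@H](c2cn(S(=O)(=O)N(C)C)cn2)[C@H]1c1cn(S(=O)(=O)N(C)C)cn1
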